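## Plan

1. Cuts: first C7–allyl (retro-Claisen to the O6 allyl ether), then the C2=C3 double bond (retro-dehydrogenation), then O1–C2 and C2–C3 together, which removes C2 with its trimethoxyphenyl group as a one-carbon unit.
2. Enabling feature: C2 is a single carbon between O1 and C3. The furan ring can therefore be built from the four-atom unit O1–C7a–C3a–C3 of ring A, used as an ortho-quinone methide (carbonyl at C7a, ethylidene on C3a), and a benzylic sulfonium ylide carbon that acts first as nucleophile and then as electrophile.
3. Forward: isovanillin → allyl ether → Dakin-type oxidation → 3-allyloxy-4-methoxyphenol → one-pot sulfonylethylation para to the allyloxy group. In parallel, trimethoxybenzyl chloride is converted into its dimethylsulfonium salt.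
4. The furan ring is the only ring made. It closes in step 5 and is aromatised by DDQ in step 6. The allyl group is carried as the O6 protecting group, so that neither a C-allyl unit nor a free phenol is exposed to DDQ, and a final Claisen shift moves it to C7 and frees the 6-OH.
5. Stereochemistry: the target has no stereocentre. Step 5 creates a racemic trans C2/C3 pair, which step 6 removes.

Key step: step 5

Remark: the target SMILES contains no stereocentre and no stereogenic double bond, so the compound is achiral and no enantioselective step is needed. Racemic intermediates are drawn as one enantiomer.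

## Route

Step 1
Reactants: 1 isovanillin (3-hydroxy-4-methoxybenzaldehyde); 2 allyl bromide
Product: 3 3-(allyloxy)-4-methoxybenzaldehyde
Conditions: K2CO3, DMF, rt
Reagents that add atoms: none
Why: Williamson ether synthesis, in which the phenoxide of 1 is alkylated by the allylic bromide (SN2) while the aldehyde is inert to carbonate.

Step 2
Reactants: 3 3-(allyloxy)-4-methoxybenzaldehyde
Product: 5 3-(allyloxy)-4-methoxyphenol, via 3-(allyloxy)-4-methoxyphenyl formate 4 (not isolated)
Conditions: mCPBA, CH2Cl2, 0 °C to rt; then MeOH, cat. K2CO3, rt
Reagents that add atoms: mCPBA, OOC(=O)c1cccc(Cl)c1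
Why: Baeyer–Villiger (Dakin-type) oxidation, in which the aryl group activated by the para-methoxy substituent migrates much faster than the peracid epoxidises the electron-poor monosubstituted alkene of the allyl ether, followed by mild methanolysis of the formate.

Step 3
Reactants: 5 3-(allyloxy)-4-methoxyphenol; 6 acetaldehyde; 7 sodium p-toluenesulfinate
Product: 9 rac-5-(allyloxy)-4-methoxy-2-[1-(4-methylbenzenesulfonyl)ethyl]phenol, via rac-5-(allyloxy)-2-(1-hydroxyethyl)-4-methoxyphenol 8 (not isolated)
Conditions: HCO2H/H2O (1:1), rt, closed flask
Reagents that add atoms: none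
Why: Three-component Mannich-type sulfonylalkylation as used for sesamol and 3,4-dialkoxyphenols, in which acid-promoted hydroxyalkylation occurs at C6 (ortho to OH and para to the allyloxy group, whereas C2 is flanked by two oxygens) and the ionised benzylic alcohol is captured at sulfur by the sulfinic acid to give a sulfone that should crystallise from the medium, the new stereocentre being racemic and destroyed in step 5.

Step 4
Reactants: 10 3,4,5-trimethoxybenzyl chloride; 11 dimethyl sulfide
Product: 12 dimethyl(3,4,5-trimethoxybenzyl)sulfonium chloride
Conditions: Me2S (excess), MeCN, rt; Et2O trituration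
Reagents that add atoms: none
Why: S-alkylation of a dialkyl sulfide by an activated benzylic chloride (SN2 sulfonium salt formation), driven by separation of the salt from the solvent.

Step 5
Reactants: 9 rac-5-(allyloxy)-4-methoxy-2-[1-(4-methylbenzenesulfonyl)ethyl]phenol; 12 dimethyl(3,4,5-trimethoxybenzyl)sulfonium chloride
Product: 16 rac-(2S,3S)-6-(allyloxy)-5-methoxy-3-methyl-2-(3,4,5-trimethoxyphenyl)-2,3-dihydro-1-benzofuran (2,3-trans), via ortho-quinone methide 13 (not isolated), via sulfonium ylide 14 (not isolated), via sulfonium phenoxide betaine 15 (not isolated)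
Conditions: Cs2CO3 (3 equiv), MeCN, rt; 9 added slowly to 12 (1.5 equiv)
Reagents that add atoms: none
Why: Caesium carbonate deprotonates phenol 9, whose phenoxide, assisted by the para-allyloxy group, expels p-toluenesulfinate (1,4-elimination) to give ortho-quinone methide 13 with the carbonyl at the future C7a and the ethylidene on the future C3a, while the same base reversibly converts salt 12 into the benzylic ylide 14. Conjugate addition of the ylide carbon to the ethylidene carbon forms C2–C3 and re-aromatises ring A to betaine 15, and its phenoxide then displaces dimethyl sulfide at C2 in a 5-exo-tet SN2 closure that forms O1–C2 and the dihydrofuran ring. The closest known reaction type is the carbonate-mediated formal [4+1] annulation of ortho-quinone methides released from 2-(1-tosylalkyl)phenols with sulfonium ylides, which gives trans-2,3-dihydrobenzofurans. The two new stereocentres at C2 and C3 are set relative to each other by the anti placement of aryl and methyl in the ring-closing transition state, reached through reversible betaine formation; the product is racemic and both centres vanish in step 6, so neither the trans/cis outcome nor enantiocontrol affects the target. The selectivity that matters is chemoselectivity: the ylide must intercept 13 before it tautomerises to the 2-vinylphenol or oligomerises and before the phenoxide is benzylated by 12, which the fast sulfinate loss from the electron-rich ring, the slow addition of 9 and the excess of 12 should secure.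

Step 6
Reactants: 16 rac-(2S,3S)-6-(allyloxy)-5-methoxy-3-methyl-2-(3,4,5-trimethoxyphenyl)-2,3-dihydro-1-benzofuran
Product: 17 6-(allyloxy)-5-methoxy-3-methyl-2-(3,4,5-trimethoxyphenyl)-1-benzofuran
Conditions: DDQ (1.2 equiv), dry 1,4-dioxane, 80 °C
Reagents that add atoms: none
Why: DDQ dehydrogenation as applied to dihydrobenzofuran neolignans, in which hydride is abstracted from the benzylic C3–H (the cation is stabilised by O1 and by the para O6 ether) and the C2 proton is then lost, giving the aromatic furan and removing both stereocentres, while the aryl allyl ether offers no comparably hydridic C–H.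

Step 7
Reactants: 17 6-(allyloxy)-5-methoxy-3-methyl-2-(3,4,5-trimethoxyphenyl)-1-benzofuran
Product: 19 5-methoxy-3-methyl-7-(prop-2-en-1-yl)-2-(3,4,5-trimethoxyphenyl)-1-benzofuran-6-ol (target), via ortho-dienone 18 (not isolated)
Conditions: PhNEt2, 200 °C, sealed tube (Ar)
Reagents that add atoms: none
Why: Aromatic Claisen rearrangement, a concerted [3,3]-sigmatropic shift of the allyl aryl ether to C7, the only free ortho position (C5 carries OMe, so migration there is unproductive and reversible), followed by tautomerisation of dienone 18 to the phenol without creating a stereocentre.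

## Compound list

1 | isovanillin (3-hydroxy-4-methoxybenzaldehyde) | O=Cc1ccc(OC)c(O)c1 | starting material
2 | allyl bromide | C=CCBr | starting material
3 | 3-(allyloxy)-4-methoxybenzaldehyde | C=CCOc1cc(C=O)ccc1OC | intermediate
4 | 3-(allyloxy)-4-methoxyphenyl formate | C=CCOc1cc(OC=O)ccc1OC | intermediate (not isolated)
5 | 3-(allyloxy)-4-methoxyphenol | C=CCOc1cc(O)ccc1OC | intermediate
6 | acetaldehyde | CC=O | starting material
7 | sodium p-toluenesulfinate | Cc1ccc(S(=O)[O-])cc1.[Na+] | starting material
8 | rac-5-(allyloxy)-2-(1-hydroxyethyl)-4-methoxyphenol (one enantiomer drawn) | C=CCOc1cc(O)c([C@H](C)O)cc1OC | intermediate (not isolated)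
9 | rac-5-(allyloxy)-4-methoxy-2-[1-(4-methylbenzenesulfonyl)ethyl]phenol (one enantiomer drawn) | C=CCOc1cc(O)c([C@H](C)S(=O)(=O)c2ccc(C)cc2)cc1OC | intermediate
10 | 3,4,5-trimethoxybenzyl chloride | COc1cc(CCl)cc(OC)c1OC | starting material
11 | dimethyl sulfide | CSC | starting material
12 | dimethyl(3,4,5-trimethoxybenzyl)sulfonium chloride | C[S+](C)Cc1cc(OC)c(OC)c(OC)c1.[Cl-] | intermediate
13 | (6E)-3-(allyloxy)-6-ethylidene-4-methoxycyclohexa-2,4-dien-1-one (ortho-quinone methide) | C/C=C1\C=C(OC)C(OCC=C)=CC1=O | intermediate (not isolated)
14 | dimethylsulfonium (3,4,5-trimethoxyphenyl)methylide | C[S+](C)[CH-]c1cc(OC)c(OC)c(OC)c1 | intermediate (not isolated)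
15 | rac-(1R,2S)-dimethyl[2-(4-allyloxy-5-methoxy-2-oxidophenyl)-1-(3,4,5-trimethoxyphenyl)propyl]sulfonium (zwitterion; one enantiomer drawn; the diastereomer that closes to trans-16 with inversion at C2) | C=CCOc1cc([O-])c(cc1OC)[C@H](C)[C@H](c1cc(OC)c(OC)c(OC)c1)[S+](C)C | intermediate (not isolated)
16 | rac-(2S,3S)-6-(allyloxy)-5-methoxy-3-methyl-2-(3,4,5-trimethoxyphenyl)-2,3-dihydro-1-benzofuran (2,3-trans; one enantiomer drawn) | COc1cc2c(cc1OCC=C)O[C@H](c1cc(OC)c(OC)c(OC)c1)[C@H]2C | intermediate
17 | 6-(allyloxy)-5-methoxy-3-methyl-2-(3,4,5-trimethoxyphenyl)-1-benzofuran | C=CCOc1cc2oc(-c3cc(OC)c(OC)c(OC)c3)c(C)c2cc1OC | intermediate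
18 | rac-7-allyl-5-methoxy-3-methyl-2-(3,4,5-trimethoxyphenyl)-1-benzofuran-6(7H)-one (one enantiomer drawn) | C=CC[C@H]1C(=O)C(OC)=CC2=C1OC(c1cc(OC)c(OC)c(OC)c1)=C2C | intermediate (not isolated)
19 | 5-methoxy-3-methyl-7-(prop-2-en-1-yl)-2-(3,4,5-trimethoxyphenyl)-1-benzofuran-6-ol (CNP0110777.0) | C=CCc1c(O)c(OC)cc2c(C)c(-c3cc(OC)c(OC)c(OC)c3)oc12 | target

## Step count and risks

Total steps: 7. Longest linear sequence: 6 (steps 1, 2, 3, 5, 6, 7); step 4 is a one-step side branch.

Steps most likely to fail:

**Step 5.** Deprotonation of the semi-stabilised sulfonium salt by carbonate may lag behind release of the quinone methide. The quinone methide would then tautomerise to the vinylphenol or oligomerise, or the phenoxide would be benzylated by the salt. The fallback replaces the [4+1] annulation by the acid-mediated formal [3+2] cycloaddition of a para-quinone monoketal with a propenylarene, which is established for dihydrobenzofuran neolignans. It sets out from phenol 5. Oxidation with PhI(OAc)2 in MeOH at 0 °C should give 3-(allyloxy)-4,4-dimethoxycyclohexa-2,5-dien-1-one F1. Treatment of this ketal with purchased (E)-isoelemicin [(E)-1,2,3-trimethoxy-5-(prop-1-enyl)benzene] and TMSOTf in CH2Cl2/MeCN at low temperature should ionise it. The alkene is expected to attack the unhindered C6 terminus and the resulting benzylic cation to be closed by the carbonyl oxygen, giving the trans-dihydrobenzofuran. The route is rejoined at 16, before step 6.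

**Step 3.** In the acidic three-component medium the benzylic cation may be captured by a second molecule of phenol (diarylethane formation), or acetaldehyde may self-condense, faster than sulfinate adds. The fallback builds the side chain stepwise, setting out from phenol 5. Magnesium-mediated ortho-formylation (MgCl2, Et3N, paraformaldehyde, MeCN, reflux) should give 4-(allyloxy)-2-hydroxy-5-methoxybenzaldehyde F2. Addition of MeMgBr (2.2 equiv, THF, 0 °C) gives benzylic alcohol 8, now isolated. Its benzylic hydroxyl is exchanged for the sulfonyl group with p-toluenesulfinic acid in CH2Cl2 at rt, returning to the route at 9.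

**Step 7.** At 200 °C the electron-rich benzofuran may degrade, or the newly formed ortho-allylphenol may cyclise onto the alkene, faster than the [3,3] shift goes to completion. The fallback replaces the sigmatropic shift by a cross-coupling, setting out from 17. Palladium-catalysed deallylation (cat. Pd(PPh3)4, morpholine, THF, rt) should give 5-methoxy-3-methyl-2-(3,4,5-trimethoxyphenyl)-1-benzofuran-6-ol F3. Bromination at the only free position ortho to the hydroxyl (NBS, 1.0 equiv, MeCN, −20 °C, dark) gives 7-bromo-5-methoxy-3-methyl-2-(3,4,5-trimethoxyphenyl)-1-benzofuran-6-ol F4. Stille coupling with allyltributylstannane (cat. Pd(PPh3)4, DMF, 90 °C) then delivers the target, returning to the route at 19.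

## Further compounds

F1 | step 5 | 3-(allyloxy)-4,4-dimethoxycyclohexa-2,5-dien-1-one | C=CCOC1=CC(=O)C=CC1(OC)OC
F2 | step 3 | 4-(allyloxy)-2-hydroxy-5-methoxybenzaldehyde | C=CCOc1cc(O)c(C=O)cc1OC
F3 | step 7 | 5-methoxy-3-methyl-2-(3,4,5-trimethoxyphenyl)-1-benzofuran-6-ol | COc1cc2c(C)c(-c3cc(OC)c(OC)c(OC)c3)oc2cc1O
F4 | step 7 | 7-bromo-5-methoxy-3-methyl-2-(3,4,5-trimethoxyphenyl)-1-benzofuran-6-ol | COc1cc2c(C)c(-c3cc(OC)c(OC)c(OC)c3)oc2c(Br)c1O
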